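Both halves of the target come from (+)-catechin. Everything rests on the bond between C4 of the upper pyran ring and C8 of the lower A ring. The key step is a Lewis-acid Friedel–Crafts coupling: the C4 benzylic cation of a 4-alkoxycatechin 3-xanthate, stabilised by its phloroglucinol A ring, is attacked by C8 of penta-O-benzylcatechin, the aromatic CH flanked by O1 and the 7-oxygen. The upper C3 oxygen is a temporary stereocontroller: as the xanthate it directs the arene trans to itself, hence cis to the 2-aryl group, and is then excised by radical deoxygenation before global hydrogenolysis.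

Key step: step 5

Remark on the chemistry: the ether made in step 3 is drawn as the 4β (4S, 3,4-cis) isomer; either C4 epimer would serve, because this centre is ionised in step 5.

Step 1
Reactants: 1 (+)-catechin
Product: 2 5,7,3',4'-tetra-O-benzyl-(+)-catechin, (2R,3S), 3-OH free
Conditions: BnBr (4.4 equiv), K2CO3, DMF, 0 °C to rt, under Ar
Reagents that add atoms: benzyl bromide, BrCc1ccccc1
Why: Williamson etherification in which carbonate deprotonates only the four phenols, so the secondary 3-OH stays free and neither stereocentre is touched.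

Step 2
Reactants: 2 5,7,3',4'-tetra-O-benzyl-(+)-catechin
Product: 3 3,5,7,3',4'-penta-O-benzyl-(+)-catechin, (2R,3S)
Conditions: NaH, BnBr, DMF, 0 °C to rt
Reagents that add atoms: benzyl bromide, BrCc1ccccc1
Why: Williamson etherification of the secondary alcohol through its sodium alkoxide, which leaves the lower half without a free hydroxyl so that only the upper C3 oxygen will carry the deoxygenation handle.

Step 3
Reactants: 2 5,7,3',4'-tetra-O-benzyl-(+)-catechin
Product: 4 (2R,3S,4S)-5,7-bis(benzyloxy)-2-[3,4-bis(benzyloxy)phenyl]-4-(2-ethoxyethoxy)chroman-3-ol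
Conditions: DDQ (2 equiv), 2-ethoxyethanol (5 equiv), CH2Cl2, rt
Reagents that add atoms: 2-ethoxyethanol, CCOCCO
Why: Oxidative benzylic C–H etherification, in which DDQ abstracts hydride from C4 (para to the 7-benzyloxy group) and the alcohol traps the quinone-methide cation, expected cis to the free 3-OH; this C4 configuration is erased again in step 5.

Step 4
Reactants: 4 the 4-(2-ethoxyethoxy) ether
Product: 6 O-[(2R,3S,4S)-5,7-bis(benzyloxy)-2-[3,4-bis(benzyloxy)phenyl]-4-(2-ethoxyethoxy)chroman-3-yl] S-methyl dithiocarbonate, via sodium xanthate salt 5 (not isolated)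
Conditions: NaH, imidazole (cat.), THF, 0 °C; CS2; then MeI, 0 °C to rt
Reagents that add atoms: carbon disulfide, S=C=S; iodomethane, CI
Why: Xanthate formation (first stage of a Barton–McCombie deoxygenation), in which the C3 alkoxide adds to CS2 and the dithiocarbonate salt is S-methylated, with retention at C3 because the C3–O bond is not broken.

Step 5
Reactants: 6 the 4-alkoxy 3-O-xanthate electrophile; 3 penta-O-benzyl-(+)-catechin
Product: 8 nona-O-benzyl catechin-(4α→8)-catechin carrying the S-methyl dithiocarbonate on the upper O3 (upper unit 2R,3S,4S; lower unit 2R,3S), via C4 benzylic cation 7 (not isolated)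
Conditions: 3 (4 equiv), TMSOTf (0.2 equiv), 4 Å MS, CH2Cl2, −78 to −40 °C; Et3N quench
Reagents that add atoms: none
Why: TMSOTf ionises the C4 ether of 6, 2-ethoxyethanol leaves, and the C4 cation 7 forms, a quinone-methide-type ion stabilised by O1 and the 5- and 7-benzyloxy groups of the upper A ring. C8 of 3, the free aromatic CH between O1 and the 7-benzyloxy group, attacks it in a Friedel–Crafts alkylation and loses a proton, which forms the C4–C8 bond; the closest known reaction type is the Lewis-acid condensation of 4-alkoxyflavan-3-ol derivatives with benzylated flavan-3-ols used for B-type procyanidins. No ring is closed. The one new stereocentre, C4, is controlled by the adjacent C3 centre: the β-oriented 3-O-dithiocarbonate covers the β-face, either by reversible capture of the cation through its thiocarbonyl sulfur (a cis-fused 1,3-oxathiolan-2-ylium ion, the analogue of the acetoxonium ion of 3-O-acyl groups) or simply by its bulk, so the arene should enter from the α-face, trans to O3 and therefore cis to the 2-aryl group (4S). The step needs C8 rather than C6 attack and cross- rather than self-condensation: the first is the known preference of 5,7-di-O-benzylflavan-3-ols, the second is secured by the low temperature and the excess of 3, which is recovered.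

Step 6
Reactants: 8 the coupled xanthate
Product: 9 nona-O-benzyl derivative of the target (upper unit 2S,4S with C3 now CH2; lower unit 2R,3S)
Conditions: Bu3SnH (3 equiv), AIBN (cat.), toluene, 90 °C
Reagents that add atoms: none
Why: Barton–McCombie deoxygenation, in which the stannyl radical adds to C=S, β-scission gives the secondary C3 radical and tin hydride at high concentration reduces it before it can fragment, so C3 becomes CH2 while C2 and C4 keep their configuration.

Step 7
Reactants: 9 the nona-O-benzyl 3-deoxy dimer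
Product: 10 CNP0180676.1 (upper unit 2S,4S; lower unit 2R,3S)
Conditions: H2 (1 atm), Pd(OH)2/C, THF/MeOH/H2O, rt
Reagents that add atoms: none
Why: Catalytic hydrogenolysis of all nine benzyl ethers under neutral conditions, as is routine for benzylated procyanidins, leaving the interflavan C4–C8 bond and the four stereocentres unaffected.

Compound list
1 | (+)-catechin, (2R,3S) | Oc1cc(O)c2c(c1)O[C@H](c1ccc(O)c(O)c1)[C@@H](O)C2 | starting material
2 | 5,7,3',4'-tetra-O-benzyl-(+)-catechin | c1ccccc1COc1cc(OCc2ccccc2)c2c(c1)O[C@H](c1ccc(OCc3ccccc3)c(OCc3ccccc3)c1)[C@@H](O)C2 | intermediate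
3 | 3,5,7,3',4'-penta-O-benzyl-(+)-catechin | c1ccccc1COc1cc(OCc2ccccc2)c2c(c1)O[C@H](c1ccc(OCc3ccccc3)c(OCc3ccccc3)c1)[C@@H](OCc1ccccc1)C2 | intermediate
4 | (2R,3S,4S)-4-(2-ethoxyethoxy)-5,7,3',4'-tetra-O-benzylcatechin | c1ccccc1COc1cc(OCc2ccccc2)c2c(c1)O[C@H](c1ccc(OCc3ccccc3)c(OCc3ccccc3)c1)[C@@H](O)[C@H]2OCCOCC | intermediate
5 | sodium O-(flavan-3-yl) dithiocarbonate of 4 (not isolated) | c1ccccc1COc1cc(OCc2ccccc2)c2c(c1)O[C@H](c1ccc(OCc3ccccc3)c(OCc3ccccc3)c1)[C@@H](OC(=S)[S-])[C@H]2OCCOCC.[Na+] | intermediate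
6 | 3-O-[(methylsulfanyl)carbonothioyl] derivative of 4 (S-methyl xanthate) | c1ccccc1COc1cc(OCc2ccccc2)c2c(c1)O[C@H](c1ccc(OCc3ccccc3)c(OCc3ccccc3)c1)[C@@H](OC(=S)SC)[C@H]2OCCOCC | intermediate
7 | C4 benzylic cation of 6 (not isolated) | c1ccccc1COc1cc(OCc2ccccc2)c2c(c1)O[C@H](c1ccc(OCc3ccccc3)c(OCc3ccccc3)c1)[C@@H](OC(=S)SC)[CH+]2 | intermediate
8 | nona-O-benzyl catechin-(4α→8)-catechin, upper 3-O-xanthate | c1ccccc1COc1cc(OCc2ccccc2)c2c(c1)O[C@H](c1ccc(OCc3ccccc3)c(OCc3ccccc3)c1)[C@@H](OC(=S)SC)[C@@H]2c1c(OCc2ccccc2)cc(OCc2ccccc2)c2c1O[C@H](c1ccc(OCc3ccccc3)c(OCc3ccccc3)c1)[C@@H](OCc1ccccc1)C2 | intermediate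
9 | nona-O-benzyl derivative of the target | c1ccccc1COc1cc(OCc2ccccc2)c2c(c1)O[C@H](c1ccc(OCc3ccccc3)c(OCc3ccccc3)c1)C[C@@H]2c1c(OCc2ccccc2)cc(OCc2ccccc2)c2c1O[C@H](c1ccc(OCc3ccccc3)c(OCc3ccccc3)c1)[C@@H](OCc1ccccc1)C2 | intermediate
10 | CNP0180676.1 | Oc1cc(O)c2c(c1)O[C@H](c1ccc(O)c(O)c1)C[C@@H]2c1c(O)cc(O)c2c1O[C@H](c1ccc(O)c(O)c1)[C@@H](O)C2 | target

Total step count: 7. Longest linear sequence: 6 steps (1 → 2 → 4 → 6 → 8 → 9 → 10, steps 1, 3, 4, 5, 6 and 7); step 2 is the side branch to nucleophile 3.

Steps most likely to fail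

Step 5. The arene may enter with poor facial selectivity at C4, the Lewis acid may engage the thiocarbonyl group so that the cation is diverted on sulfur, or the electrophile may self-condense. The fallback sets out from 4 and returns at 8, using the established acetate participation. Compound 4 is acetylated (Ac2O, pyridine, DMAP) to the 3-O-acetyl-4-(2-ethoxyethoxy) ether F1. TMSOTf-catalysed coupling of F1 with 3 at −78 °C, steered by the acetoxonium ion, should give the 3,4-trans nona-O-benzyl dimer acetate F2. Methanolysis (K2CO3, MeOH/THF) should free the upper 3-hydroxyl to give the dimer alcohol F3, the only free hydroxyl in the molecule. Xanthate formation on F3 (NaH, CS2, MeI) then gives 8.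

Step 6. The C3 radical may fragment by loss of the O1 phenoxyl (ring opening) before hydrogen transfer, or the xanthate may undergo thermal syn-elimination instead of chain reduction. The fallback sets out from 8 and returns at 10, turning the elimination into the method. Chugaev thermolysis of 8 (o-dichlorobenzene, about 160 °C) should give the 4-aryl-flav-2-ene F4 and/or the 4-aryl-flav-3-ene F5, since both H2 and H4 are cis to the xanthate. Hydrogenation under the conditions of step 7 (H2, Pd(OH)2/C) should add hydrogen to the face opposite the remaining benzylic aryl group. In either alkene this restores the 2,4-cis arrangement (2S,4S), and the benzyl ethers are cleaved in the same operation to give 10.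

Step 7. Cleavage of the nine benzyl ethers may stall, and long exposure may bring hydrogenolysis of the benzylic C2–O1 bonds or scission of the interflavan bond. The fallback sets out from 9 and returns at 10 by Lewis-acid dealkylation in place of hydrogenolysis: BCl3 with pentamethylbenzene as benzyl-cation scavenger, CH2Cl2, −78 °C. No new compound arises (F0).

Further compounds
F1 | step 5 | (2R,3S,4S)-3-O-acetyl-4-(2-ethoxyethoxy)-5,7,3',4'-tetra-O-benzylcatechin | c1ccccc1COc1cc(OCc2ccccc2)c2c(c1)O[C@H](c1ccc(OCc3ccccc3)c(OCc3ccccc3)c1)[C@@H](OC(C)=O)[C@H]2OCCOCC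
F2 | step 5 | nona-O-benzyl catechin-(4α→8)-catechin, upper 3-O-acetate | c1ccccc1COc1cc(OCc2ccccc2)c2c(c1)O[C@H](c1ccc(OCc3ccccc3)c(OCc3ccccc3)c1)[C@@H](OC(C)=O)[C@@H]2c1c(OCc2ccccc2)cc(OCc2ccccc2)c2c1O[C@H](c1ccc(OCc3ccccc3)c(OCc3ccccc3)c1)[C@@H](OCc1ccccc1)C2
F3 | step 5 | nona-O-benzyl catechin-(4α→8)-catechin, upper 3-OH free | c1ccccc1COc1cc(OCc2ccccc2)c2c(c1)O[C@H](c1ccc(OCc3ccccc3)c(OCc3ccccc3)c1)[C@@H](O)[C@@H]2c1c(OCc2ccccc2)cc(OCc2ccccc2)c2c1O[C@H](c1ccc(OCc3ccccc3)c(OCc3ccccc3)c1)[C@@H](OCc1ccccc1)C2
F4 | step 6 | nona-O-benzyl 4-aryl-flav-2-ene (C2=C3 in the upper unit, C4 retained) | c1ccccc1COc1cc(OCc2ccccc2)c2c(c1)OC(c1ccc(OCc3ccccc3)c(OCc3ccccc3)c1)=C[C@@H]2c1c(OCc2ccccc2)cc(OCc2ccccc2)c2c1O[C@H](c1ccc(OCc3ccccc3)c(OCc3ccccc3)c1)[C@@H](OCc1ccccc1)C2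
F5 | step 6 | nona-O-benzyl 4-aryl-flav-3-ene (C3=C4 in the upper unit, C2 retained) | c1ccccc1COc1cc(OCc2ccccc2)c2c(c1)O[C@H](c1ccc(OCc3ccccc3)c(OCc3ccccc3)c1)C=C2c1c(OCc2ccccc2)cc(OCc2ccccc2)c2c1O[C@H](c1ccc(OCc3ccccc3)c(OCc3ccccc3)c1)[C@@H](OCc1ccccc1)C2
F0 | step 7 | none | none
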